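## Structural features

The target is a linear array of four benzene rings; it has no stereocentre and no ring other than these four. Ring A (4-hydroxyphenyl) is joined through a CH2CH2 bridge to C1 of ring B, which carries a methoxy group at C3 and, at C5, the oxygen of a diaryl ether to the para-phenylene ring C. Ring C is joined through a second CH2CH2 bridge to C6 of ring D, a 2-hydroxy-4-methoxybenzoic acid. The fragile part is ring D: an electron-rich salicylic acid loses CO2 on heating or in acid, and its carboxyl group sits between two ortho substituents, so an ordinary ester there could only be hydrolysed under forcing conditions. The real difficulty is connectivity and the differentiation of six oxygen functions (two phenols, two methyl ethers, one diaryl ether, one acid), together with the all-meta pattern of ring B, which oxygen-directed electrophilic substitution cannot deliver. The two bridges look alike but differ chemically: only the one at ring D has a benzylic carbon acidified by an ortho ester. The key step uses the other bridge: its two carbons are bonded to C4 of ring A and to C1 of ring B, two aryl–carbon bonds that an alkyne can supply, with propiolic acid as a two-carbon unit whose ends react at different temperatures.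

## Logic of the disconnections

16 from 15. No skeletal bond is cut. The saturated bridge between rings A and B is raised to a triple bond, and the two phenols and the carboxyl group are capped as benzyl groups. One catalytic hydrogenation then saturates the bridge and frees all three functions, and the hindered, decarboxylation-prone carboxyl is released under neutral conditions without hydrolysis. The demand is that 15 holds nothing else that hydrogen over palladium attacks and that no catalyst poison is carried into the last step.

15 from 11, 12 and 13. The bonds cut are C4 of ring A to one alkyne carbon and C1 of ring B to the other. Cutting both at once removes the whole bridge and leaves a protected ring A iodide (12), a linchpin (13) that loses its third carbon as CO2, and a bromide (11) holding rings B, C and D. The monoarylated alkynoic acid 14 forms and is consumed in the same flask. The demand is chemoselectivity: the iodide must react first, at the C–H end of 13, and the bromide second, at the carboxyl end. Compound 11 must therefore carry exactly one halogen, and its ester and ethers must tolerate an amidine base at 80 °C.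

11 from 4 and 9. The bond cut is the CH2–CH2 bond of the bridge between rings C and D. The cut is placed there because the methyl group of 4 is acidified by the ortho ester and becomes a carbon nucleophile (10), while the benzylic carbon on ring C is a natural electrophile. This separates ring D, which comes from a purchasable acid, from the diaryl ether half. The demand is an anion that alkylates faster than it condenses with its own ester, and a base stoichiometry that leaves the aryl bromide of 9 alone.

9 from 8, 8 from 7, and 7 from 5 and 6. The benzylic bromide is traced back through the alcohol to the aldehyde, and then the diaryl ether is cut at the O–C bond on ring C. That side is chosen because a para-formyl group activates ring C for nucleophilic aromatic substitution, whereas ring B has no activating group. Ring B then enters as 5 with its 1,3,5 pattern already in place, and the ether forms without copper and without a statistical coupling of a dihalide. The demand is only that the unactivated C–Br bond survives carbonate at about 110 °C.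

4 from 3, 3 from 2, and 2 from 1. Three O–C bonds are cut in the reverse of their order of formation. The order follows acidity and chelation: the carboxyl first, then the free hydroxyl para to it (methyl), then the hydrogen-bonded ortho hydroxyl (benzyl). The gain is that all of ring D comes from 1. The demand is site selectivity in the methylation.

## Other disconnections considered

Alternative 1: The cut runs through ring D, at its C1–C6 and C2–C3 bonds, so that the ring is assembled from the (E)-enone A1 and dimethyl malonate A2.
- Forward key step: the malonate anion adds to the β-carbon of A1 (Michael addition), the methyl ketone enolate closes onto one malonate ester (Claisen condensation), and the racemic trans dihydroresorcylate A3 results. Oxidation to the aromatic level, methylation of the C4 oxygen, ester cleavage and debenzylation would follow.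
- In favour: the pattern of ring D (carboxyl between an oxygen and the chain, second oxygen para to the carboxyl) is written into the annulation. The reagents are cheap and no transition metal is needed. The two adjacent stereocentres of A3 need no control, because aromatisation erases them.
- Against, here: a ring with this pattern is purchasable, so the annulation builds what can be bought. A1 must already contain rings A, B and C with the A–B bridge and the diaryl ether, which this cut does nothing to make. The product is a methyl ester at the most hindered position, whose hydrolysis would need forcing base on a decarboxylation-prone acid.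
- Comparison: in mechanistic reliability the enolate cascade is the equal of the chosen key step, and in reagent cost and freedom from palladium it is the better. On structure it is weaker, because the harder bonds are left to a separate sequence. On step economy it is weaker, with about four operations after the key step against one.

Alternative 2: The cut runs through ring B, which would be formed from the cyclobutenone A4 and the aryl ethynyl ether A5.
- Forward key step: on heating, A4 opens to a vinylketene, which adds A5 in a [2+2] sense. A second four-electron ring opening, a 6π closure and tautomerisation give the 3-aryloxy-5-alkylphenol A6. Methylation of the new phenol, selective cleavage of the ring D methyl ether ortho to the ester, loss of the tert-butyl group and debenzylation would follow.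
- In favour: the 1,3,5 pattern of ring B follows from the mechanism with no regiochemical ambiguity. The step is thermal, neutral and metal-free. It joins the ring A half to the C–D half at a late stage, so it is the equal of the chosen plan in convergence. The A–B bridge arrives saturated, so no reduction is needed, which is a point in its favour.
- Against, here: the all-meta pattern of ring B can be bought, so the regiocontrol has no value in this case. A5 is an aryl ynol ether, a hydration-sensitive class usually reached by strong-base elimination, which the ester and benzylic positions of that fragment would have to survive. A4 needs its own multi-step synthesis. A6 carries the wrong oxygen pattern at two places (a free phenol on ring B, two methyl ethers on ring D).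
- Comparison: on structure the two plans are equal in convergence. On mechanism the benzannulation is less well supported for aryl ethynyl ethers than the palladium coupling is for aryl halides. On step economy it is weaker, both before the key step and after it (three or four operations against one).

Alternative 3: The cut is at the bond from C6 of ring D to the bridge, with a lactone C–O bond formed in the same step, so that ring D comes from 2,4-dimethoxybenzoic acid A7 and the bridge from the aroyl sulfoxonium ylide A8.
- Forward key step: with [Cp*RhCl2]2 and NaOAc the carboxylate directs metalation of the only free ortho C–H by trivalent rhodium. The ylide inserts as a carbene with loss of the sulfoxide, and cyclodehydration gives the 3-arylisocoumarin A9. Hydrogenation of the C3–C4 double bond, hydrogenolysis of the benzylic lactone C–O bond and of the benzyl ether, and selective cleavage of the C8 methyl ether would follow.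
- In favour: ring D comes from a very cheap acid without prefunctionalisation. There is one ortho C–H, so regiochemistry is not in question. No strong base or low temperature is needed. The A–B bridge is already saturated.
- Against, here: A8 needs rings A, B and C fully assembled, so the A–B bridge and the diaryl ether still have to be made by other means. Hydrogenolysis of the lactone C–O bond of a 3-aryl-3,4-dihydroisocoumarin is slower than O-debenzylation and may need acid or pressure. One of two ring D methyl ethers (three in the molecule) must then be cleaved selectively.
- Comparison: for the C–D bridge this catalytic C–H route is the better of the two in operational simplicity and functional-group tolerance, when set against the lateral lithiation of the chosen plan. On structure it is otherwise equal, with no stereochemical issue in either. On step economy it is weaker: two or three less certain operations follow the key step, and the ring A–B problem is left unsolved.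

Key step: step 8

Remark on the chemistry: ring B is taken as the catalogue phenol 5 and joined to ring C by nucleophilic aromatic substitution before the C–D bridge is made. This avoids a late statistical mono-etherification of a symmetrical dihalide and a 4-silyloxybenzyl halide that ionises readily to a quinone methide. LiN(iPr)2 (LDA) is assumed to be used as a commercial solution.

## Route

Step 1
Reactants: 1 2,4-dihydroxy-6-methylbenzoic acid
Product: 2 benzyl 2,4-dihydroxy-6-methylbenzoate
Conditions: BnBr (1.05 equiv), KHCO3, DMF, rt
Reagents that add atoms: benzyl bromide, BrCc1ccccc1
Why: Carboxylate O-alkylation (SN2 esterification): hydrogen carbonate ionises only the carboxylic acid, so the phenols stay free, and room temperature avoids the thermal decarboxylation to which this acid is prone.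

Step 2
Reactants: 2 benzyl 2,4-dihydroxy-6-methylbenzoate
Product: 3 benzyl 2-hydroxy-4-methoxy-6-methylbenzoate
Conditions: MeI (1.1 equiv), K2CO3 (1.1 equiv), acetone, rt to 40 °C
Reagents that add atoms: iodomethane, CI
Why: Williamson ether synthesis under site control: the C2 hydroxyl is held in a hydrogen bond to the ester carbonyl and is the weaker acid, so limited base and iodomethane should alkylate the C4 hydroxyl preferentially, as is usual for orsellinate esters.

Step 3
Reactants: 3 benzyl 2-hydroxy-4-methoxy-6-methylbenzoate
Product: 4 benzyl 2-(benzyloxy)-4-methoxy-6-methylbenzoate
Conditions: BnBr (1.3 equiv), K2CO3, DMF, 60 °C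
Reagents that add atoms: benzyl bromide, BrCc1ccccc1
Why: Williamson benzylation of the remaining chelated phenol, which needs the polar solvent and heat; the benzyl ester is inert to carbonate in dry DMF.

Step 4
Reactants: 5 3-bromo-5-methoxyphenol; 6 4-fluorobenzaldehyde
Product: 7 4-(3-bromo-5-methoxyphenoxy)benzaldehyde
Conditions: K2CO3, DMF, 110 °C
Reagents that add atoms: none
Why: Nucleophilic aromatic substitution (SNAr): the para-formyl group stabilises the anionic σ-adduct and fluoride is the best leaving group for this mechanism, while the unactivated C–Br bond of 5 is untouched, so the diaryl ether forms without copper and without a statistical problem.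

Step 5
Reactants: 7 4-(3-bromo-5-methoxyphenoxy)benzaldehyde
Product: 8 [4-(3-bromo-5-methoxyphenoxy)phenyl]methanol
Conditions: NaBH4, MeOH/THF, 0 °C
Reagents that add atoms: none
Why: Borohydride reduction of an aromatic aldehyde; the aryl bromide, the methyl ether and the diaryl ether are inert to this hydride.

Step 6
Reactants: 8 [4-(3-bromo-5-methoxyphenoxy)phenyl]methanol
Product: 9 1-bromo-3-[4-(bromomethyl)phenoxy]-5-methoxybenzene
Conditions: CBr4, PPh3, CH2Cl2, 0 °C to rt
Reagents that add atoms: carbon tetrabromide, BrC(Br)(Br)Br
Why: Appel reaction of a primary benzylic alcohol; the neutral conditions avoid the acid that could trigger Friedel–Crafts self-alkylation of the electron-rich ring B by the benzylic bromide.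

Step 7
Reactants: 4 benzyl 2-(benzyloxy)-4-methoxy-6-methylbenzoate; 9 1-bromo-3-[4-(bromomethyl)phenoxy]-5-methoxybenzene
Product: 11 benzyl 2-(benzyloxy)-6-[2-[4-(3-bromo-5-methoxyphenoxy)phenyl]ethyl]-4-methoxybenzoate, via benzylic lithium species 10 (not isolated)
Conditions: 4 (1.1 equiv), LiN(iPr)2 (1.05 equiv), THF, −78 °C; then 9 (1.0 equiv), −78 to −40 °C; aq NH4Cl
Reagents that add atoms: none
Why: Lateral (benzylic) lithiation of an ortho-toluate ester followed by SN2 alkylation: the amide base removes a methyl proton to give an extended ester enolate, as in routine amide-base enolisation of benzyl esters, and the primary benzylic bromide of 9 is far more electrophilic than its aryl bromide, which a stabilised carbanion does not exchange. Keeping 4 in slight excess over the base leaves no free amide to metalate ring B.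

Step 8
Reactants: 12 1-(benzyloxy)-4-iodobenzene; 13 propiolic acid; 11 benzyl 2-(benzyloxy)-6-[2-[4-(3-bromo-5-methoxyphenoxy)phenyl]ethyl]-4-methoxybenzoate
Product: 15 benzyl 2-(benzyloxy)-6-[2-[4-[3-[2-(4-benzyloxyphenyl)ethynyl]-5-methoxyphenoxy]phenyl]ethyl]-4-methoxybenzoate, via 3-[4-(benzyloxy)phenyl]prop-2-ynoic acid 14 (not isolated)
Conditions: 12 (1.2 equiv), 13 (1.2 equiv), PdCl2(PPh3)2 (5 mol %), dppb (10 mol %), DBU (2.5 equiv), DMSO, rt; then 11 (1.0 equiv), 80 °C
Reagents that add atoms: none
Why: Zerovalent palladium formed from PdCl2(PPh3)2 inserts into the C–I bond of 12 at room temperature, the amidine deprotonates the terminal C–H of the propiolate, and alkynyl transfer to divalent palladium with reductive elimination gives 14 as its DBU salt (copper-free Sonogashira coupling). After 11 is added and the mixture is heated, oxidative addition of the C–Br bond, binding of the alkynoate to divalent palladium, loss of CO2 to an aryl(alkynyl)palladium species and reductive elimination form the second aryl–alkyne bond. The closest known reaction type is the one-pot Sonogashira and decarboxylative coupling of propiolic acid with an aryl iodide and then an aryl bromide to give unsymmetrical diarylalkynes. No ring is closed and no stereocentre is formed. The selectivity needed is between the two halides and between the two ends of the linchpin: the iodide reacts at room temperature before the bromide is present, and the carboxylate does not decarboxylate until heated, so the second alkyne terminus stays masked. Using 12 and 13 in equal amounts leaves no iodide to compete for 14 in the second stage. In 11 the only C–Br bond sits meta to both oxygen substituents of ring B, which therefore do not retard oxidative addition, and the benzyl ester, benzyl ethers and diaryl ether are inert to DBU in dry DMSO. Any 14 that loses CO2 early becomes a terminal arylalkyne, which can still couple with 11 under the same conditions.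

Step 9
Reactants: 15 benzyl 2-(benzyloxy)-6-[2-[4-[3-[2-(4-benzyloxyphenyl)ethynyl]-5-methoxyphenoxy]phenyl]ethyl]-4-methoxybenzoate
Product: 16 2-hydroxy-6-[2-[4-[3-[2-(4-hydroxyphenyl)ethyl]-5-methoxyphenoxy]phenyl]ethyl]-4-methoxybenzoic acid
Conditions: H2 (1 atm), 10% Pd/C, THF/MeOH, rt
Reagents that add atoms: none
Why: Heterogeneous catalytic hydrogenation and hydrogenolysis: the diarylalkyne takes up two equivalents of hydrogen and the three benzylic C–O bonds (one ester, two aryl ethers) are cleaved on the same catalyst, which frees the hindered carboxyl without hydrolysis; methyl ethers, the diaryl ether and the arene rings are inert at this pressure.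

## Compound list

1 | 2,4-dihydroxy-6-methylbenzoic acid | Cc1cc(O)cc(O)c1C(=O)O | starting material
2 | benzyl 2,4-dihydroxy-6-methylbenzoate | Cc1cc(O)cc(O)c1C(=O)OCc1ccccc1 | intermediate
3 | benzyl 2-hydroxy-4-methoxy-6-methylbenzoate | Cc1cc(OC)cc(O)c1C(=O)OCc1ccccc1 | intermediate
4 | benzyl 2-(benzyloxy)-4-methoxy-6-methylbenzoate | Cc1cc(OC)cc(OCc2ccccc2)c1C(=O)OCc1ccccc1 | intermediate
5 | 3-bromo-5-methoxyphenol | COc1cc(O)cc(Br)c1 | starting material
6 | 4-fluorobenzaldehyde | O=Cc1ccc(F)cc1 | starting material
7 | 4-(3-bromo-5-methoxyphenoxy)benzaldehyde | COc1cc(Br)cc(Oc2ccc(C=O)cc2)c1 | intermediate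
8 | [4-(3-bromo-5-methoxyphenoxy)phenyl]methanol | COc1cc(Br)cc(Oc2ccc(CO)cc2)c1 | intermediate
9 | 1-bromo-3-[4-(bromomethyl)phenoxy]-5-methoxybenzene | COc1cc(Br)cc(Oc2ccc(CBr)cc2)c1 | intermediate
10 | benzyl 2-(benzyloxy)-6-(lithiomethyl)-4-methoxybenzoate (not isolated) | [Li]Cc1cc(OC)cc(OCc2ccccc2)c1C(=O)OCc1ccccc1 | intermediate
11 | benzyl 2-(benzyloxy)-6-[2-[4-(3-bromo-5-methoxyphenoxy)phenyl]ethyl]-4-methoxybenzoate | COc1cc(Br)cc(Oc2ccc(CCc3cc(OC)cc(OCc4ccccc4)c3C(=O)OCc3ccccc3)cc2)c1 | intermediate
12 | 1-(benzyloxy)-4-iodobenzene | Ic1ccc(OCc2ccccc2)cc1 | starting material
13 | propiolic acid | C#CC(=O)O | starting material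
14 | 3-[4-(benzyloxy)phenyl]prop-2-ynoic acid (not isolated) | O=C(O)C#Cc1ccc(OCc2ccccc2)cc1 | intermediate
15 | benzyl 2-(benzyloxy)-6-[2-[4-[3-[2-(4-benzyloxyphenyl)ethynyl]-5-methoxyphenoxy]phenyl]ethyl]-4-methoxybenzoate | COc1cc(C#Cc2ccc(OCc3ccccc3)cc2)cc(Oc2ccc(CCc3cc(OC)cc(OCc4ccccc4)c3C(=O)OCc3ccccc3)cc2)c1 | intermediate
16 | 2-hydroxy-6-[2-[4-[3-[2-(4-hydroxyphenyl)ethyl]-5-methoxyphenoxy]phenyl]ethyl]-4-methoxybenzoic acid | COc1cc(CCc2ccc(O)cc2)cc(Oc2ccc(CCc3cc(OC)cc(O)c3C(=O)O)cc2)c1 | target

## Step count and least certain steps

Total step count: 9. Longest linear sequence: 6 steps (steps 1, 2, 3, 7, 8, 9; the branch through steps 4, 5, 6 and then 7, 8, 9 is equally long).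

Step 8 (key step). The most likely failures are processes that consume the arylpropiolate before it meets the bromide: a second arylation by residual iodide if the first stage runs too warm, giving a symmetrical diarylalkyne, or oxidative dimerisation of decarboxylated alkyne if air enters. A slow second stage could also expose the benzyl ester to wet base for a long time. Fallback: from 11, a two-component copper-free Sonogashira coupling with the purchasable 1-(benzyloxy)-4-ethynylbenzene F1 (PdCl2(MeCN)2, XPhos, Cs2CO3, MeCN, 80 °C) forms only the ring B C1–alkyne bond and returns to the route at 15.

Step 7. The benzylic anion may condense with un-ionised ester (Claisen-type self-condensation). Deprotonation may compete at the ester O–CH2 group, followed by acyl migration. The product, which is also laterally acidic, may quench the anion and then be alkylated twice. Excess amide may metalate ring B next to the bromine. Fallback: the acid and the ortho phenol are tied up as an acetonide, a substrate class on which lateral lithiation is well established. From 1, acetone with trifluoroacetic anhydride and trifluoroacetic acid should give 7-hydroxy-2,2,5-trimethyl-4H-1,3-benzodioxin-4-one F2. MeI and K2CO3 then give 7-methoxy-2,2,5-trimethyl-4H-1,3-benzodioxin-4-one F3. LiN(iPr)2 at −78 °C followed by 9 gives 5-[2-[4-(3-bromo-5-methoxyphenoxy)phenyl]ethyl]-7-methoxy-2,2-dimethyl-4H-1,3-benzodioxin-4-one F4. Opening with benzyl alcohol and NaH gives benzyl 2-[2-[4-(3-bromo-5-methoxyphenoxy)phenyl]ethyl]-6-hydroxy-4-methoxybenzoate F5, and BnBr with K2CO3 in DMF returns to the route at 11.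

Step 2. Alkylation may run on to the chelated C2 hydroxyl, or C-methylation of the resorcinol ring may occur if base or iodomethane is in excess, which would erode the site selectivity. Fallback: from 2, a Mitsunobu etherification with methanol, PPh3 and diisopropyl azodicarboxylate in THF, which engages only the more acidic, non-chelated C4 hydroxyl, returns to the route at 3; this fallback makes no new compound (F0).

Step 9. Hydrogenolysis may stall through poisoning of the catalyst by phosphine or sulfur residues carried over from step 8, leaving the hindered benzyl ester or the ortho benzyl ether in place, or reduction of the alkyne may stop at the stilbene. Fallback: saturation and deprotection are separated. From 15, hydrogenation over Pd/C moderated with Ph2S should reduce only the triple bond to give benzyl 2-(benzyloxy)-6-[2-[4-[3-[2-(4-benzyloxyphenyl)ethyl]-5-methoxyphenoxy]phenyl]ethyl]-4-methoxybenzoate F6. BCl3 with pentamethylbenzene as cation scavenger in CH2Cl2 at −78 °C then removes the three benzyl groups by Lewis-acid cleavage while sparing the methyl ethers, and returns to the route at 16.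

## Further compounds

F1 | step 8 | 1-(benzyloxy)-4-ethynylbenzene | C#Cc1ccc(OCc2ccccc2)cc1
F2 | step 7 | 7-hydroxy-2,2,5-trimethyl-4H-1,3-benzodioxin-4-one | Cc1cc(O)cc2OC(C)(C)OC(=O)c12
F3 | step 7 | 7-methoxy-2,2,5-trimethyl-4H-1,3-benzodioxin-4-one | Cc1cc(OC)cc2OC(C)(C)OC(=O)c12
F4 | step 7 | 5-[2-[4-(3-bromo-5-methoxyphenoxy)phenyl]ethyl]-7-methoxy-2,2-dimethyl-4H-1,3-benzodioxin-4-one | COc1cc(Br)cc(Oc2ccc(CCc3cc(OC)cc4OC(C)(C)OC(=O)c34)cc2)c1
F5 | step 7 | benzyl 2-[2-[4-(3-bromo-5-methoxyphenoxy)phenyl]ethyl]-6-hydroxy-4-methoxybenzoate | COc1cc(Br)cc(Oc2ccc(CCc3cc(OC)cc(O)c3C(=O)OCc3ccccc3)cc2)c1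
F0 | step 2 | none | none
F6 | step 9 | benzyl 2-(benzyloxy)-6-[2-[4-[3-[2-(4-benzyloxyphenyl)ethyl]-5-methoxyphenoxy]phenyl]ethyl]-4-methoxybenzoate | COc1cc(CCc2ccc(OCc3ccccc3)cc2)cc(Oc2ccc(CCc3cc(OC)cc(OCc4ccccc4)c3C(=O)OCc3ccccc3)cc2)c1
A1 | alternative 1 | (E)-6-[4-[3-[2-(4-benzyloxyphenyl)ethyl]-5-methoxyphenoxy]phenyl]hex-3-en-2-one | CC(=O)/C=C/CCc1ccc(Oc2cc(OC)cc(CCc3ccc(OCc4ccccc4)cc3)c2)cc1
A2 | alternative 1 | dimethyl malonate | COC(=O)CC(=O)OC
A3 | alternative 1 | racemic trans-methyl 6-[2-[4-[3-[2-(4-benzyloxyphenyl)ethyl]-5-methoxyphenoxy]phenyl]ethyl]-2-hydroxy-4-oxocyclohex-2-ene-1-carboxylate (one enantiomer drawn) | COC(=O)[C@@H]1[C@@H](CCc2ccc(Oc3cc(OC)cc(CCc4ccc(OCc5ccccc5)cc4)c3)cc2)CC(=O)C=C1O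
A4 | alternative 2 | 3-[2-(4-benzyloxyphenyl)ethyl]cyclobut-2-en-1-one | O=C1C=C(CCc2ccc(OCc3ccccc3)cc2)C1
A5 | alternative 2 | tert-butyl 2-[2-(4-ethynyloxyphenyl)ethyl]-4,6-dimethoxybenzoate | C#COc1ccc(CCc2cc(OC)cc(OC)c2C(=O)OC(C)(C)C)cc1
A6 | alternative 2 | tert-butyl 2-[2-[4-[3-[2-(4-benzyloxyphenyl)ethyl]-5-hydroxyphenoxy]phenyl]ethyl]-4,6-dimethoxybenzoate | Oc1cc(CCc2ccc(OCc3ccccc3)cc2)cc(Oc2ccc(CCc3cc(OC)cc(OC)c3C(=O)OC(C)(C)C)cc2)c1
A7 | alternative 3 | 2,4-dimethoxybenzoic acid | COc1ccc(C(=O)O)c(OC)c1
A8 | alternative 3 | 1-[4-[3-[2-(4-benzyloxyphenyl)ethyl]-5-methoxyphenoxy]phenyl]-2-[dimethyl(oxo)-λ6-sulfanylidene]ethan-1-one | CS(C)(=O)=CC(=O)c1ccc(Oc2cc(OC)cc(CCc3ccc(OCc4ccccc4)cc3)c2)cc1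
A9 | alternative 3 | 3-[4-[3-[2-(4-benzyloxyphenyl)ethyl]-5-methoxyphenoxy]phenyl]-6,8-dimethoxy-1H-isochromen-1-one | COc1cc(OC)c2c(c1)C=C(c1ccc(Oc3cc(OC)cc(CCc4ccc(OCc5ccccc5)cc4)c3)cc1)OC2=O
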